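**Retrosynthetic overview**
1. Target 34 ← 12-ketone 31 (hydride) ← ketol 30 by an α-ketol shift of C16 from C12 to C13. The strategy rests on the secondary C12 carbinol next to the bridgehead tertiary C13 carbinol (bearing C16) in the bicyclo[3.2.1]octane of rings C and D.
2. 30 ← C12–C16 closure (palladium enolate alkenylation) of α-silyloxy ketone 28 ← conjugate 2-bromoallylation at C8 of enone 24 ← Birch reduction of the anisole ring C of 20.
3. 20 ← ring A by aldol (C3–C4) ← γ-lactone by intramolecular Michael addition (C4–C5) ← C10 carbinol by catalytic asymmetric allylboration of indanone 5 ← Friedel–Crafts closure of ring B.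
4. Order of ring formation: B (on aromatic C), lactone, A, dearomatised C, the C15–C16 bridge (bicyclo[2.2.2]octane), then D by the ketol shift.

Key step: step 20

Convention: gibberellane atom numbers are used (ring A C1–C5, C10; ring B C5, C6, C8, C9, C10; ring C C8, C9, C11–C14; ring D C8, C13–C16; C7 carboxyl on C6; C18 methyl and C19 lactone carbonyl on C4; C17 methylene). α is the face of ring B carrying the lactone oxygen and C4; β is the face carrying H5, H9, C7 and C1. TBS = tert-butyldimethylsilyl, TES = triethylsilyl.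
Remark: C6 bears an acidic hydrogen next to its ester or acid and is drawn from 12 on in the configuration expected at equilibrium (C7 β, trans to C4); the base and acid steps 6, 14, 18 and 20 allow this equilibration.

Step 1
Reactants: 1 methyl 2-(3-methoxyphenyl)acetate; 2 tert-butyl bromoacetate
Product: 3 4-tert-butyl 1-methyl 2-(3-methoxyphenyl)butanedioate (racemic)
Conditions: LiN(iPr)2, THF, −78 °C; then 2, −78 to 0 °C
Reagents that add atoms: none
Why: Alkylation of the ester enolate (SN2 on the α-bromo ester) puts C5 and C10 on C6, whose configuration is left racemic because it stays epimerisable and is settled later under thermodynamic control.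

Step 2
Reactants: 3
Product: 5 methyl 6-methoxy-3-oxoindane-1-carboxylate (racemic), via half acid 4 (not isolated)
Conditions: CF3CO2H, CH2Cl2, 23 °C; then (CF3CO)2O, 0 to 23 °C
Reagents that add atoms: none
Why: Acidolysis of the tert-butyl ester and intramolecular Friedel–Crafts acylation through the mixed anhydride close ring B para to the methoxy group, the only activated and unhindered position beside the side chain.

Step 3
Reactants: 5; 6 diisopropyl prop-2-enylboronate
Product: 7 methyl (3S)-3-hydroxy-6-methoxy-3-(prop-2-enyl)indane-1-carboxylate (both C1 epimers)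
Conditions: (R)-3,3'-dibromo-1,1'-bi-2-naphthol (15 mol%), PhMe/PhCF3, −35 °C
Reagents that add atoms: none
Why: Diol-catalysed asymmetric allylboration of the aryl ketone is expected to deliver the allyl group (C1–C3) to the Re face of C10, which fixes the quaternary carbinol from which all other stereocentres are relayed; the antipodal catalyst is the remedy if the sense of induction is the opposite.

Step 4
Reactants: 7
Product: 9 methyl (1S)-1-hydroxy-5-methoxy-1-(prop-2-enyl)-1H-indene-3-carboxylate, via C6 phenylselenide 8 (not isolated)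
Conditions: LiN(iPr)2 (2.2 equiv), THF, −78 °C; PhSeBr; then H2O2, pyridine, CH2Cl2, 0 to 23 °C
Reagents that add atoms: none
Why: Selenenylation of the ester enolate and syn-elimination of the selenoxide give the C5=C6 unsaturated ester, which removes the uncontrolled C6 centre and makes C5 electrophilic.

Step 5
Reactants: 9; 10 propanoic anhydride
Product: 11 methyl (1S)-5-methoxy-1-(propanoyloxy)-1-(prop-2-enyl)-1H-indene-3-carboxylate
Conditions: LiN(SiMe3)2, THF, −78 °C; then 10, −78 to 0 °C
Reagents that add atoms: none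
Why: O-acylation of the tertiary lithium alkoxide hangs the C4/C18/C19 propanoate on the C10 oxygen.

Step 6
Reactants: 11
Product: 12 methyl 6-methoxy-3-methyl-2-oxo-8b-(prop-2-enyl)-3,3a,4,8b-tetrahydro-2H-indeno[1,2-b]furan-4-carboxylate (cis-fused lactone; C3 methyl epimers)
Conditions: LiN(iPr)2, THF, −78 to −20 °C; AcOH
Reagents that add atoms: none
Why: Intramolecular Michael addition (5-exo-trig) of the propanoate enolate carbon C4 to C5 of the α-aryl acrylate forms the C4–C5 bond and the γ-lactone, the tether forcing the new bond onto the face of the C10 oxygen, and C6 is protonated to the more stable ester trans to C4.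

Step 7
Reactants: 12
Product: 13 6-methoxy-3-methyl-2-oxo-8b-(prop-2-enyl)-3,3a,4,8b-tetrahydro-2H-indeno[1,2-b]furan-4-carboxylic acid
Conditions: LiOH, THF/H2O, 23 °C; then aq. HCl to pH 3
Reagents that add atoms: water, O
Why: Saponification of the unhindered methyl ester gives the carboxylate that keeps C6–H from enolising in the later base steps, and any opened lactone recloses on acidification because only the C19 carboxyl is cis to the C10 hydroxyl.

Step 8
Reactants: 13
Product: 14 8b-(3-hydroxypropyl)-6-methoxy-3-methyl-2-oxo-3,3a,4,8b-tetrahydro-2H-indeno[1,2-b]furan-4-carboxylic acid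
Conditions: 9-BBN-H (3 equiv), THF, 0 to 23 °C; then NaOH, H2O2, 0 °C; aq. HCl
Reagents that add atoms: hydrogen peroxide, OO
Why: Anti-Markovnikov hydroboration–oxidation of the terminal alkene places the oxygen on C3.

Step 9
Reactants: 14
Product: 15 6-methoxy-3-methyl-2-oxo-8b-(3-oxopropyl)-3,3a,4,8b-tetrahydro-2H-indeno[1,2-b]furan-4-carboxylic acid
Conditions: Dess–Martin periodinane, NaHCO3, CH2Cl2, 0 to 23 °C
Reagents that add atoms: none
Why: Dess–Martin oxidation of the primary alcohol stops at the C3 aldehyde.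

Step 10
Reactants: 15
Product: 16 3-hydroxy-13-methoxy-20-norgibberella-8,11,13-triene-7,19-dioic acid 19,10-lactone (C3 epimers)
Conditions: KOtBu (2.2 equiv), THF/t-BuOH, 0 °C; aq. HCl
Reagents that add atoms: none
Why: Intramolecular aldol addition of the lactone enolate carbon C4 to the C3 aldehyde closes ring A, the bridged lactone allowing only the C4 configuration with the methyl group exo, while C6 cannot compete because it is α to a carboxylate.

Step 11
Reactants: 16
Product: 17 13-methoxy-3-oxo-20-norgibberella-8,11,13-triene-7,19-dioic acid 19,10-lactone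
Conditions: Dess–Martin periodinane, NaHCO3, CH2Cl2, 23 °C
Reagents that add atoms: none
Why: Oxidation of both C3 epimers to one ketone removes the poorly controlled aldol centre.

Step 12
Reactants: 17
Product: 18 3β-hydroxy-13-methoxy-20-norgibberella-8,11,13-triene-7,19-dioic acid 19,10-lactone
Conditions: K[BH(s-Bu)3] (3 equiv), THF, −78 °C; AcOH at −78 °C
Reagents that add atoms: none
Why: The bulky hydride should attack the C3 ketone equatorially and give the axial 3β alcohol (anti to the lactone bridge), as in hindered-hydride reductions of 4,4-disubstituted cyclohexan-3-ones, and the cold quench prevents retro-aldol epimerisation.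

Step 13
Reactants: 18
Product: 20 3β-(tert-butyldimethylsilyloxy)-13-methoxy-20-norgibberella-8,11,13-triene-7,19-dioic acid 19,10-lactone, via silyl ester 19 (not isolated)
Conditions: t-BuMe2SiOTf (2.5 equiv), 2,6-lutidine, CH2Cl2, 0 °C; then AcOH, THF/H2O
Reagents that add atoms: tert-butyldimethylsilyl trifluoromethanesulfonate, CC(C)(C)[Si](C)(C)OS(=O)(=O)C(F)(F)F
Why: Silylation protects the 3-hydroxyl against retro-aldol epimerisation in all later base steps, and the labile silyl ester is hydrolysed in the work-up.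

Step 14
Reactants: 20
Product: 23 3β-(tert-butyldimethylsilyloxy)-13-oxo-20-norgibberell-8(14)-ene-7,19-dioic acid 19,10-lactone (9β-H), via hydroxy diacid lithium salt 21 (not isolated), via dihydroanisole 22 (not isolated)
Conditions: LiOH, THF/H2O, 50 °C, then evaporation; Li, NH3(l), THF, t-BuOH, −78 to −33 °C; NH4Cl; then 2 M HCl, THF, 23 °C
Reagents that add atoms: water, O
Why: Birch reduction of the anisole ring is run on the ring-opened alkoxide dicarboxylate so that the benzylic C10–O bond is not hydrogenolysed, after which aqueous acid hydrolyses the enol ether, moves the double bond into conjugation (C8=C14) and recloses the lactone, C9 being protonated under thermodynamic control to the isomer with C11 anti to C1 (9β-H).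

Step 15
Reactants: 23
Product: 24 methyl 3β-(tert-butyldimethylsilyloxy)-13-oxo-20-norgibberell-8(14)-en-7-oate 19,10-lactone
Conditions: Me3SiCHN2, PhMe/MeOH, 0 °C
Reagents that add atoms: trimethylsilyldiazomethane, C[Si](C)(C)C=[N+]=[N-]
Why: Methylation of the carboxylic acid by the diazoalkane gives the C7 methyl ester needed for the Lewis acid step that follows.

Step 16
Reactants: 24; 25 2-bromoallyltrimethylsilane
Product: 26 ketone from 24 with C8–C14 saturated and a 2-bromoprop-2-enyl group (C15–C17) on C8 cis to H9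
Conditions: TiCl4, CH2Cl2, −78 °C
Reagents that add atoms: none
Why: Hosomi–Sakurai conjugate addition of the allylsilane to the β,β-disubstituted enone creates the quaternary C8 with C15 cis to H9, the usual result of axial attack anti to the ring bond at the γ-carbon of a bicyclic enone (cis-hydrindanone).

Step 17
Reactants: 26
Product: 28 12-(triethylsilyloxy) derivative of ketone 26 (C12 epimers), via triethylsilyl enol ether 27 (not isolated)
Conditions: LiN(iPr)2, THF, −78 °C; Et3SiCl; then mCPBA, NaHCO3, CH2Cl2, 0 °C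
Reagents that add atoms: chlorotriethylsilane, CC[Si](Cl)(CC)CC; 3-chloroperoxybenzoic acid, OOC(=O)c1cccc(Cl)c1
Why: Kinetic enolisation away from the quaternary C8 and Rubottom oxidation of the silyl enol ether put the oxygen on C12 with silyl migration to it, the C12 configuration being irrelevant because this carbon is enolised again in the next step.

Step 18
Reactants: 28
Product: 29 methyl ester lactone with C16 bonded to C12 (bicyclo[2.2.2]octane C8/C12 with bridges C9–C11 and C13–C14 and C15–C16): 12-OTES and 13-oxo and 16(17)-methylene and 3β-OTBS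
Conditions: Pd(PPh3)4 (10 mol%), KOPh, THF, 65 °C
Reagents that add atoms: none
Why: Proposed new method: oxidative addition of zerovalent palladium into the alkenyl bromide, capture of the alkenylpalladium bromide by the C12 enolate of the α-silyloxy ketone and reductive elimination should forge the C12–C16 bond, only the C12 enolate being able to reach C16 (the C14 enolate would have to close a four-membered ring) and C15 on the β face of C8 dictating the C12 configuration; the closest known reaction is the palladium-catalysed intramolecular α-alkenylation of ketone enolates at CH or CH2 carbons, which has not been shown for an α-silyloxy methine that becomes a bridgehead tertiary carbinol.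

Step 19
Reactants: 29
Product: 30 12-hydroxy-13-oxo bicyclo[2.2.2]octane ketol (C16 on C12; 3β-OTBS; C7 methyl ester)
Conditions: HF·pyridine, pyridine, THF, 0 °C
Reagents that add atoms: none
Why: Buffered fluoride removes the triethylsilyl ether faster than the hindered secondary tert-butyldimethylsilyl ether and is not basic enough to start the ketol shift.

Step 20
Reactants: 30
Product: 31 methyl 3β-(tert-butyldimethylsilyloxy)-13-hydroxy-12-oxo-20-norgibberell-16-en-7-oate 19,10-lactone
Conditions: KN(SiMe3)2 (1.05 equiv), THF, −78 to −20 °C; AcOH at −78 °C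
Reagents that add atoms: none
Why: Deprotonation of the C12 hydroxyl gives an alkoxide, and re-formation of C=O at C12 drives a concerted suprafacial 1,2-shift of the C12–C16 bond onto the C13 carbonyl carbon (α-ketol or acyloin rearrangement), the C13 oxygen becoming the bridgehead alkoxide. The closest known reaction type is the base- or Lewis-acid-mediated α-ketol rearrangement of bridgehead hydroxy ketones that turns bicyclo[2.2.2]octanes into bicyclo[3.2.1]octanes. Ring D (C8, C15, C16, C13, C14) closes by this 1,2-shift, that is by contraction of the six-membered ring C8–C15–C16–C12–C13–C14, while ring C (C8, C9, C11, C12, C13, C14) is kept. The new stereocentre C13 is set by the cage, because C16 can reach only the face of the C13 carbonyl on which the C15–C16 bridge already lies, which leaves the hydroxyl equatorial on ring C. The step needs migration of C16 and not of C11, which are equally well aligned with the carbonyl π* orbital; the sp2 carbon C16 should migrate faster because its π bond assists the shift, and 31 is favoured over 30 by the change from a boat cyclohexanone in a bicyclo[2.2.2]octane to a chair cyclohexanone in a bicyclo[3.2.1]octane. One equivalent of base, low temperature and a cold acidic quench keep the slower alkyl shifts to conjugated isomers and enolisation of the C6 ester out of play.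

Step 21
Reactants: 31
Product: 32 methyl 3β-(tert-butyldimethylsilyloxy)-12,13-dihydroxy-20-norgibberell-16-en-7-oate 19,10-lactone (12-hydroxyl axial and cis to the 13-hydroxyl)
Conditions: Li[BH(s-Bu)3], THF, −78 °C; NH4Cl
Reagents that add atoms: none
Why: Hydride reduction under steric approach control: the α face of the C12 ketone is closed by C10 and its lactone oxygen, which are syn-axial to C12, so hydride enters from the β face and the new hydroxyl is axial, cis to the C13 hydroxyl and anti to the C15–C16 bridge.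

Step 22
Reactants: 32
Product: 33 3β-(tert-butyldimethylsilyloxy)-12,13-dihydroxy-20-norgibberell-16-ene-7,19-dioic acid 19,10-lactone
Conditions: n-PrSH, n-BuLi, HMPA, 23 °C; aq. HCl
Reagents that add atoms: none
Why: SN2 demethylation of the hindered C7 methyl ester by lithium propanethiolate leaves the lactone, whose alkyl carbon is tertiary, and the silyl-protected 3-oxygen untouched.

Step 23
Reactants: 33
Product: 34 CNP0260503.1 (3β,12,13-trihydroxy-20-norgibberell-16-ene-7,19-dioic acid 19,10-lactone)
Conditions: HF·pyridine, THF, 23 °C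
Reagents that add atoms: none
Why: Cleavage of the silyl ether by fluoride under weakly acidic conditions frees the 3β-hydroxyl without the retro-aldol epimerisation that base would cause.

**Compound list**
1 | methyl 2-(3-methoxyphenyl)acetate | COC(=O)Cc1cccc(OC)c1 | starting material
2 | tert-butyl bromoacetate | BrCC(=O)OC(C)(C)C | starting material
3 | 4-tert-butyl 1-methyl 2-(3-methoxyphenyl)butanedioate (racemic) | COC(=O)C(CC(=O)OC(C)(C)C)c1cccc(OC)c1 | intermediate
4 | 4-methoxy-3-(3-methoxyphenyl)-4-oxobutanoic acid (racemic, not isolated) | COC(=O)C(CC(=O)O)c1cccc(OC)c1 | intermediate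
5 | methyl 6-methoxy-3-oxo-2,3-dihydro-1H-indene-1-carboxylate (racemic; C1 = C6, C3 = C10) | COC(=O)C1CC(=O)c2ccc(OC)cc12 | intermediate
6 | diisopropyl prop-2-enylboronate | C=CCB(OC(C)C)OC(C)C | starting material
7 | methyl (3S)-3-hydroxy-6-methoxy-3-(prop-2-enyl)-2,3-dihydro-1H-indene-1-carboxylate (both C1 epimers) | COC(=O)C1C[C@@](O)(CC=C)c2ccc(OC)cc12 | intermediate
8 | methyl (3S)-3-hydroxy-6-methoxy-1-(phenylselanyl)-3-(prop-2-enyl)-2,3-dihydro-1H-indene-1-carboxylate (not isolated) | COC(=O)C1([Se]c3ccccc3)C[C@@](O)(CC=C)c2ccc(OC)cc12 | intermediate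
9 | methyl (1S)-1-hydroxy-5-methoxy-1-(prop-2-enyl)-1H-indene-3-carboxylate | COC(=O)C1=C[C@@](O)(CC=C)c2ccc(OC)cc12 | intermediate
10 | propanoic anhydride | CCC(=O)OC(=O)CC | starting material
11 | methyl (1S)-5-methoxy-1-(propanoyloxy)-1-(prop-2-enyl)-1H-indene-3-carboxylate | COC(=O)C1=C[C@@](OC(=O)CC)(CC=C)c2ccc(OC)cc12 | intermediate
12 | methyl 6-methoxy-3-methyl-2-oxo-8b-(prop-2-enyl)-3,3a,4,8b-tetrahydro-2H-indeno[1,2-b]furan-4-carboxylate; lactone cis-fused, ester trans to the C3a–C3 bond, C3 methyl epimers (C8b = C10, C3a = C5, C4 = C6, C3 = C4 of the target) | COc1ccc2c(c1)[C@@H](C(=O)OC)[C@@H]1C(C)C(=O)O[C@@]12CC=C | intermediate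
13 | the 4-carboxylic acid corresponding to 12 | COc1ccc2c(c1)[C@@H](C(=O)O)[C@@H]1C(C)C(=O)O[C@@]12CC=C | intermediate
14 | 8b-(3-hydroxypropyl) analogue of 13 | COc1ccc2c(c1)[C@@H](C(=O)O)[C@@H]1C(C)C(=O)O[C@@]12CCCO | intermediate
15 | 8b-(3-oxopropyl) analogue of 13 (C3 aldehyde) | COc1ccc2c(c1)[C@@H](C(=O)O)[C@@H]1C(C)C(=O)O[C@@]12CCC=O | intermediate
16 | 3-hydroxy-13-methoxy-20-norgibberella-8,11,13-triene-7,19-dioic acid 19,10-lactone (ring C aromatic, C3 epimers) | O=C1O[C@@]23CCC(O)[C@]1(C)[C@H]2[C@H](C(=O)O)c1cc(OC)ccc13 | intermediate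
17 | 13-methoxy-3-oxo-20-norgibberella-8,11,13-triene-7,19-dioic acid 19,10-lactone | O=C1O[C@@]23CCC(=O)[C@]1(C)[C@H]2[C@H](C(=O)O)c1cc(OC)ccc13 | intermediate
18 | 3β-hydroxy-13-methoxy-20-norgibberella-8,11,13-triene-7,19-dioic acid 19,10-lactone (3-hydroxyl axial, anti to the lactone bridge) | O=C1O[C@@]23CC[C@H](O)[C@]1(C)[C@H]2[C@H](C(=O)O)c1cc(OC)ccc13 | intermediate
19 | 3-O-TBS ether 7-TBS ester of 18 (not isolated) | O=C1O[C@@]23CC[C@H](O[Si](C)(C)C(C)(C)C)[C@]1(C)[C@H]2[C@H](C(=O)O[Si](C)(C)C(C)(C)C)c1cc(OC)ccc13 | intermediate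
20 | 3β-(tert-butyldimethylsilyloxy)-13-methoxy-20-norgibberella-8,11,13-triene-7,19-dioic acid 19,10-lactone | O=C1O[C@@]23CC[C@H](O[Si](C)(C)C(C)(C)C)[C@]1(C)[C@H]2[C@H](C(=O)O)c1cc(OC)ccc13 | intermediate
21 | 3β-(tert-butyldimethylsilyloxy)-10-hydroxy-13-methoxy-20-norgibberella-8,11,13-triene-7,19-dioic acid, formed as its lithium salt (lactone opened, not isolated) | OC(=O)[C@]1(C)[C@@H](O[Si](C)(C)C(C)(C)C)CC[C@]2(O)[C@@H]1[C@H](C(=O)O)c1cc(OC)ccc12 | intermediate
22 | 11,14-dihydro derivative of 21 (8,12-diene, methyl enol ether at C13; lithium salt, not isolated) | OC(=O)[C@]1(C)[C@@H](O[Si](C)(C)C(C)(C)C)CC[C@]2(O)[C@@H]1[C@H](C(=O)O)C1=C2CC=C(OC)C1 | intermediate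
23 | 3β-(tert-butyldimethylsilyloxy)-13-oxo-20-norgibberell-8(14)-ene-7,19-dioic acid 19,10-lactone (9β-H) | O=C1O[C@@]23CC[C@H](O[Si](C)(C)C(C)(C)C)[C@]1(C)[C@H]2[C@H](C(=O)O)C1=CC(=O)CC[C@H]13 | intermediate
24 | methyl ester of 23 | O=C1O[C@@]23CC[C@H](O[Si](C)(C)C(C)(C)C)[C@]1(C)[C@H]2[C@H](C(=O)OC)C1=CC(=O)CC[C@H]13 | intermediate
25 | 2-bromoallyltrimethylsilane | C=C(Br)C[Si](C)(C)C | starting material
26 | 13-ketone from 24 with C8–C14 saturated and a 2-bromoprop-2-enyl group (C15–C17) on C8, β, cis to H9 | O=C1O[C@@]23CC[C@H](O[Si](C)(C)C(C)(C)C)[C@]1(C)[C@H]2[C@H](C(=O)OC)[C@@]1(CC(Br)=C)CC(=O)CC[C@H]13 | intermediate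
27 | 12(13)-triethylsilyl enol ether of 26 (not isolated) | O=C1O[C@@]23CC[C@H](O[Si](C)(C)C(C)(C)C)[C@]1(C)[C@H]2[C@H](C(=O)OC)[C@@]1(CC(Br)=C)CC(O[Si](CC)(CC)CC)=CC[C@H]13 | intermediate
28 | 12-(triethylsilyloxy) derivative of ketone 26 (C12 epimers) | O=C1O[C@@]23CC[C@H](O[Si](C)(C)C(C)(C)C)[C@]1(C)[C@H]2[C@H](C(=O)OC)[C@@]1(CC(Br)=C)CC(=O)C(O[Si](CC)(CC)CC)C[C@H]13 | intermediate
29 | 12-O-TES ether of ketol 30 | C=C1C[C@]23CC(=O)[C@@]1(O[Si](CC)(CC)CC)C[C@H]2[C@@]12CC[C@H](O[Si](C)(C)C(C)(C)C)[C@@](C)(C(=O)O1)[C@H]2[C@@H]3C(=O)OC | intermediate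
30 | 12-hydroxy-13-oxo ketol with C16 bonded to C12 (bicyclo[2.2.2]octane with bridgeheads C8 and C12), 16(17)-methylene, 3β-OTBS, 19,10-lactone, C7 methyl ester | C=C1C[C@]23CC(=O)[C@@]1(O)C[C@H]2[C@@]12CC[C@H](O[Si](C)(C)C(C)(C)C)[C@@](C)(C(=O)O1)[C@H]2[C@@H]3C(=O)OC | intermediate
31 | methyl 3β-(tert-butyldimethylsilyloxy)-13-hydroxy-12-oxo-20-norgibberell-16-en-7-oate 19,10-lactone | C=C1C[C@]23C[C@@]1(O)C(=O)C[C@H]2[C@@]12CC[C@H](O[Si](C)(C)C(C)(C)C)[C@@](C)(C(=O)O1)[C@H]2[C@@H]3C(=O)OC | intermediate
32 | methyl 3β-(tert-butyldimethylsilyloxy)-12,13-dihydroxy-20-norgibberell-16-en-7-oate 19,10-lactone (12-hydroxyl axial, cis to 13-hydroxyl, anti to the C15–C16 bridge) | C=C1C[C@]23C[C@@]1(O)[C@@H](O)C[C@H]2[C@@]12CC[C@H](O[Si](C)(C)C(C)(C)C)[C@@](C)(C(=O)O1)[C@H]2[C@@H]3C(=O)OC | intermediate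
33 | 7-carboxylic acid corresponding to 32 | C=C1C[C@]23C[C@@]1(O)[C@@H](O)C[C@H]2[C@@]12CC[C@H](O[Si](C)(C)C(C)(C)C)[C@@](C)(C(=O)O1)[C@H]2[C@@H]3C(=O)O | intermediate
34 | CNP0260503.1 | C=C1C[C@]23C[C@@]1(O)[C@@H](O)C[C@H]2[C@@]12CC[C@H](O)[C@@](C)(C(=O)O1)[C@H]2[C@@H]3C(=O)O | target

**Step count**
Total steps: 23. Longest linear sequence: 23 (1 → 34; compounds 2, 6, 10 and 25 are bought).

**Steps most likely to fail**

Step 18 (proposed new method). The hindered, oxygen-bearing C12 enolate may fail to couple with the alkenylpalladium species, the palladium enolate may undergo β-hydride elimination toward C11, or the base may eliminate HBr from the bromoalkene. The fallback reverses the polarity of the ring closure and uses only known reactions. It sets out from 28. NaBH4 reduces the C13 ketone to the C13 alcohol F1, Ac2O/DMAP gives the C13 acetate F2, HF·pyridine frees the C12 alcohol F3, and Dess–Martin oxidation gives the C12 ketone F4. CrCl2 with catalytic NiCl2 in DMSO (Nozaki–Hiyama–Kishi reaction) then adds C16 to the C12 carbonyl to give the bridgehead carbinol acetate F5. K2CO3 in MeOH frees the 12,13-diol F6, and Dess–Martin oxidation of its secondary hydroxyl rejoins the route at 30.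

Step 14. Several processes can go astray: hydrogenolysis of the benzylic C10–O bond during the dissolving-metal reduction; incomplete migration of the double bond into conjugation; protonation of C9 to the wrong epimer; loss of the silyl ether in acid; and decarboxylation of the vinylogous β-keto acid if the acidic solution is warmed. The fallback accepts the hydrogenolysis. It sets out from 20, which is reduced directly (Li, NH3, t-BuOH) and hydrolysed with acid to the 10-deoxy enone diacid F7. DDQ in dioxane dehydrogenates F7 to the 8(14),9-dienone diacid F8. Acid-catalysed 1,6-addition of the C19 carboxylic acid to C10 recloses the lactone and rejoins the route at 23.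

Step 20. The C11 alkyl shift may compete, the equilibrium may lie on the side of 30, further ketol shifts may follow under equilibrating conditions, and the C6 ester may enolise. The fallback closes ring D without the ketol shift. It sets out from 28. HF·pyridine gives the α-hydroxy ketone F9 and Cu(OAc)2 in MeOH oxidises it to the 12,13-diketone F10. CrCl2 with catalytic NiCl2 then adds C16 to the C13 carbonyl in a five-membered ring closure and rejoins the route at 31.

**Further compounds**
F1 | step 18 | C13 alcohol from 28 (12-OTES, C13 epimers) | O=C1O[C@@]23CC[C@H](O[Si](C)(C)C(C)(C)C)[C@]1(C)[C@H]2[C@H](C(=O)OC)[C@@]1(CC(Br)=C)CC(O)C(O[Si](CC)(CC)CC)C[C@H]13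
F2 | step 18 | C13 acetate of F1 | O=C1O[C@@]23CC[C@H](O[Si](C)(C)C(C)(C)C)[C@]1(C)[C@H]2[C@H](C(=O)OC)[C@@]1(CC(Br)=C)CC(OC(C)=O)C(O[Si](CC)(CC)CC)C[C@H]13
F3 | step 18 | 12-hydroxy 13-acetate | O=C1O[C@@]23CC[C@H](O[Si](C)(C)C(C)(C)C)[C@]1(C)[C@H]2[C@H](C(=O)OC)[C@@]1(CC(Br)=C)CC(OC(C)=O)C(O)C[C@H]13
F4 | step 18 | 12-oxo 13-acetate | O=C1O[C@@]23CC[C@H](O[Si](C)(C)C(C)(C)C)[C@]1(C)[C@H]2[C@H](C(=O)OC)[C@@]1(CC(Br)=C)CC(OC(C)=O)C(=O)C[C@H]13
F5 | step 18 | bicyclo[2.2.2]octane 12-ol 13-acetate (C16 on C12) | C=C1C[C@]23CC(OC(C)=O)[C@@]1(O)C[C@H]2[C@@]12CC[C@H](O[Si](C)(C)C(C)(C)C)[C@@](C)(C(=O)O1)[C@H]2[C@@H]3C(=O)OC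
F6 | step 18 | bicyclo[2.2.2]octane 12,13-diol | C=C1C[C@]23CC(O)[C@@]1(O)C[C@H]2[C@@]12CC[C@H](O[Si](C)(C)C(C)(C)C)[C@@](C)(C(=O)O1)[C@H]2[C@@H]3C(=O)OC
F7 | step 14 | 3β-(tert-butyldimethylsilyloxy)-13-oxo-20-norgibberell-8(14)-ene-7,19-dioic acid (no C10 oxygen, C9 and C10 epimers) | OC(=O)[C@]1(C)[C@@H](O[Si](C)(C)C(C)(C)C)CCC2[C@@H]1[C@H](C(=O)O)C1=CC(=O)CCC12
F8 | step 14 | 3β-(tert-butyldimethylsilyloxy)-13-oxo-20-norgibberella-8(14),9-diene-7,19-dioic acid | OC(=O)[C@]1(C)[C@@H](O[Si](C)(C)C(C)(C)C)CCC2=C3CCC(=O)C=C3[C@@H](C(=O)O)[C@H]12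
F9 | step 20 | 12-hydroxy ketone from 28 | O=C1O[C@@]23CC[C@H](O[Si](C)(C)C(C)(C)C)[C@]1(C)[C@H]2[C@H](C(=O)OC)[C@@]1(CC(Br)=C)CC(=O)C(O)C[C@H]13
F10 | step 20 | 12,13-diketone | O=C1O[C@@]23CC[C@H](O[Si](C)(C)C(C)(C)C)[C@]1(C)[C@H]2[C@H](C(=O)OC)[C@@]1(CC(Br)=C)CC(=O)C(=O)C[C@H]13
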